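**Compound numbering used throughout:** 1–17 as defined in the steps and the compound list below.

## Analysis of the target

Gardenin D (17) is a flavone: a 4H-chromen-4-one (benzo ring A fused to pyranone ring C) with an aryl ring B at C2. It has no stereocentre, so the problem is entirely one of regiochemistry. Ring A is fully substituted: C5 carries a hydroxyl hydrogen-bonded to the C4 carbonyl, C6, C7 and C8 carry methoxy groups, C8a carries the ring oxygen O1 and C4a carries the carbonyl carbon. Ring B has a free hydroxyl at C3' next to a methoxy group at C4'. The sensitive points are the two phenols (one chelated, one not) among four methyl ethers, the ease with which so electron-rich a ring A is oxidized to a quinone, and the tendency of the pyranone to open in strong alkali. The difficulty is to place five contiguous oxygens on ring A so that exactly one (at C5) ends up unmethylated and one (O1) ends up in the ring, while the C3' and C4' oxygens stay distinct. The strategy rests on one observation: C4a is the only ring-A carbon without an oxygen, it lies between the oxygen-bearing carbons C5 and C8a, and the oxygen pattern around it is that of 2,3,5-trimethoxy-1,4-benzoquinone (5), whose single C–H carbon becomes C4a. The C4a–C4 bond can therefore be made by joining that carbon to the formyl carbon of the 3-arylpropanal 9, the two quinone oxygens becoming O1 and the oxygen at C6.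

## Retrosynthetic reasoning

The last operation should only unmask the two phenols. Cutting the O–CH3 bond at C5 and the O–CH(CH3)2 bond at C3' of 17 leads back to the fully etherified flavone 15. The C5 ether is the only methyl ether peri to the carbonyl and the isopropyl ether is the only secondary alkyl ether, so one chelating boron Lewis acid can be asked to remove both (through the borate 16). The forward step has to leave the methyl ethers at C6, C7, C8 and C4' alone.

Ring C is opened next. The O1–C2 bond is cut and the C2=C3 double bond is taken back to a saturated CH2–CH2 link, which turns 15 into the open-chain ortho-hydroxy ketone 12. Cutting here, and not at C2–C1' or C3–C4, keeps the whole carbon chain in one piece, so no condensation is needed once the ring-A ketone exists. The forward reaction must remove four hydrogens and form one C–O bond (through 13 and 14) without harming the electron-rich rings.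

In 12 the ring-A oxygen meta to the ketone is a methyl ether. Removing that methyl gives hydroquinone 11, in which the hydroxyl ortho to the ketone is held in a hydrogen bond and the other is not. Forward, one equivalent of an alkylating agent must find only the free hydroxyl.

The central cut is the C4a–C4 bond of 11, between the ketone carbon and the one ring carbon that carries no oxygen. It divides the molecule into quinone 5, which holds all five ring-A oxygens on the right carbons, and aldehyde 9, which holds ring B and the three-carbon chain. The hydroquinone pattern of 11 is the reduced form of 5 and the aldehyde is the reduced form of the acyl group, so the union is redox-neutral and needs no activating or leaving group. Neither partner is a nucleophile at the carbon to be joined; forward, light must turn them into a radical pair (leading through 10) that combines at the lone C–H of 5.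

Quinone 5 is traced to phenol 4 by returning a methyl group to the oxygen para to the hydroxyl (an oxidative demethylation in the forward sense). Phenol 4 is traced to the symmetrical arene 1 by removing the hydroxyl. The two ring hydrogens of 1 are equivalent, so a directed metalation (via 2 and 3) introduces the oxygen with no regiochemical question.

Aldehyde 9 comes from ester 7 by lowering the oxidation state of the chain terminus (through 8), and 7 from acid 6 by removing both isopropyl groups. Acid 6 already contains the ring-B substitution pattern and all three chain carbons, so no C–C bond has to be made on this side.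

## Alternatives that were turned down

Alternative 1: Ring C is disconnected at C8a–O1 and ring A is drawn from a symmetrical 2,6-dibromo-3,4,5-trimethoxybenzoyl unit. Diketone A1 would be cyclized with CuI and K2CO3, its enol oxygen displacing one of the two equivalent ortho bromides (Ullmann-type intramolecular O-arylation), to give the 5-bromoflavone A2.
- For: ring A comes from a cheap gallate building block, the symmetry of A1 removes any choice between the two halides, and every step is thermal ground-state chemistry. On robustness and scalability of the key step this plan is probably stronger than a photoreaction.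
- Against: the C5 substituent of A2 is bromine, not oxygen. A second metal-mediated C–O bond formation is still needed at a carbon wedged between the peri carbonyl and the C6 methoxy group, and reductive loss of that bromide would give a by-product lacking the C5 oxygen that is hard to separate. A1 must also be assembled by acylation with a 2,6-disubstituted benzoyl electrophile, where O-acylation and slow C-acylation are expected.
- Comparison: step count is similar. The chosen route offers instead an intermediate (11) in which every ring-A substituent is already oxygen or carbon at the right position, with no halogen to convert later.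

Alternative 2: The C5–O bond is made last. The 5-unsubstituted flavone A3 would be hydroxylated ortho to the ketone with [RuCl2(p-cymene)]2 and PhI(OCOCF3)2 in CF3CO2H, the chromone carbonyl directing cycloruthenation at C5, to give Gardenin D 3'-acetate A4; acetate hydrolysis finishes.
- For: it is the shortest plan. A3 follows from a standard Baker–Venkataraman or chalcone sequence, no ring-A oxygen has to be told from another, and no demethylation is needed. On step economy it is clearly ahead of the chosen route.
- Against: C5–H is the only ring-A hydrogen and sits between the carbonyl and the C6 methoxy group, so the metallacycle must form at a flanked position. More seriously, the phenol that is unmasked from A4 has a methoxy group para to it (at C8). That is the motif an oxidant converts into a quinone with loss of the methyl group, the same reactivity that step 2 of the chosen route uses on purpose. The tetraoxygenated ring A would also sit in a strongly oxidizing acidic medium.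
- Comparison: the chosen route is longer, but it places the C5 oxygen by construction and never exposes the finished ring A to a hypervalent iodine oxidant.

Alternative 3: The C8–O bond is made last. The 5-hydroxyflavone A5 (C8 unsubstituted) would be treated with K2S2O8 in aqueous KOH and pyridine, then acid (Elbs persulfate oxidation para to the phenoxide), to give hydroquinone A6. Methylation of the unchelated 8-hydroxyl and debenzylation would follow.
- For: the reaction type is classical for exactly this position of flavones. The C5 hydroxyl is present and chelated from the start, so no late demethylation is needed. The endgame logic (hydroquinone, then methylation of the hydroxyl that is not hydrogen-bonded) is the same as in the chosen route.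
- Against: Elbs oxidations typically stop at partial conversion because persulfate consumes the phenoxide by other paths. The chelated 5-hydroxyl is ionized only in strong alkali, where the pyranone ring tends to open, and A6 is an air-sensitive hydroquinone in base. The oxidation comes late, on the complete flavone.
- Comparison: step count is about equal. The chosen route puts its uncertain step early, where both partners are two steps from purchased material, and uses it to form a C–C bond instead of correcting an oxidation level on the most valuable intermediate.

Key step: step 5

Assumption: compounds 1 and 6 are bought as such, and hydroquinone-level intermediates (11 in particular) are handled under argon because base and air oxidize them.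

## Route

Step 1
Reactants: 1 1,2,3,4-tetramethoxybenzene
Product: 4 2,3,4,5-tetramethoxyphenol, via aryllithium 2 (not isolated), via lithium arylborate 3 (not isolated)
Conditions: n-BuLi, TMEDA, THF, 0 °C; B(OMe)3, −78 °C → rt; 30% aq. H2O2, AcOH, 0 °C → rt
Reagents that add atoms: hydrogen peroxide, OO
Why: Directed ortho-metalation next to a methoxy group (the two ring C–H are equivalent by symmetry), borate quench and oxidative 1,2-shift of the aryl group from boron to oxygen should give the phenol; the same metalation is standard on the closely related tetramethoxytoluene of ubiquinone chemistry.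

Step 2
Reactants: 4 2,3,4,5-tetramethoxyphenol
Product: 5 2,3,5-trimethoxycyclohexa-2,5-diene-1,4-dione
Conditions: (NH4)2Ce(NO3)6 (2.2 equiv), MeCN/H2O, 0 °C
Reagents that add atoms: water, O
Why: Oxidative demethylation of a para-methoxyphenol: two one-electron oxidations by tetravalent cerium, addition of water at the methoxy-bearing para carbon and loss of methanol should give the p-quinone, the para mode being preferred over the ortho one.

Step 3
Reactants: 6 3-(3-hydroxy-4-methoxyphenyl)propanoic acid
Product: 7 propan-2-yl 3-[4-methoxy-3-(propan-2-yloxy)phenyl]propanoate
Conditions: 2-bromopropane (4 equiv), K2CO3, DMF, 70 °C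
Reagents that add atoms: 2-bromopropane, CC(C)Br
Why: Double SN2 alkylation (Williamson etherification of the phenoxide and alkylation of the carboxylate); the isopropyl ether protects the ring-B phenol through steps 5–7 and the ester is ready for partial reduction.

Step 4
Reactants: 7 propan-2-yl 3-[4-methoxy-3-(propan-2-yloxy)phenyl]propanoate
Product: 9 3-[4-methoxy-3-(propan-2-yloxy)phenyl]propanal, via aluminium hemiacetal 8 (not isolated)
Conditions: i-Bu2AlH (1.05 equiv), CH2Cl2, −78 °C; MeOH, then aq. KNaC4H4O6
Reagents that add atoms: none
Why: Partial ester reduction: the tetrahedral aluminium hemiacetal 8 is stable at −78 °C and collapses to the aldehyde only on work-up, which limits over-reduction.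

Step 5
Reactants: 5 2,3,5-trimethoxycyclohexa-2,5-diene-1,4-dione; 9 3-[4-methoxy-3-(propan-2-yloxy)phenyl]propanal
Product: 11 1-(2,5-dihydroxy-3,4,6-trimethoxyphenyl)-3-[4-methoxy-3-(propan-2-yloxy)phenyl]propan-1-one, via dienone tautomer 10 (not isolated)
Conditions: 9 (3 equiv, excess recovered), PhH (degassed), hν (visible, 400–450 nm), rt, Ar
Reagents that add atoms: none
Why: Photo-Friedel–Crafts acylation of a 1,4-quinone by an aldehyde. Visible light excites 5 to its triplet, whose carbonyl oxygen abstracts the formyl hydrogen of 9 (a weak C–H that is polarity-matched to the electrophilic oxygen), giving a semiquinone/acyl radical pair. The primary acyl radical loses CO only slowly, so it survives to combine with the semiquinone at a ring carbon ortho to the oxyl centre; the only hydrogen-bearing ring carbon of 5 is such a position, and the dienone 10 so formed should aromatize by enolization to 11. No ring is closed, and the one sp3 carbon of 10 is transient and racemic, so no stereocontrol is needed. Site selectivity is built into 5: its three other ring carbons carry methoxy groups, and coupling there would give an adduct that cannot enolize to a hydroquinone. What must be won is C- over O-acylation of the semiquinone (the hydroquinone monoester is the usual by-product of this reaction type) and formyl over benzylic or isopropyl-methine hydrogen abstraction. The levers are a non-polar solvent that keeps the radical pair caged, an excess of 9 and, if needed, benzophenone as hydrogen-abstracting mediator so that the acyl radical adds to ground-state 5. The new ketone hydrogen-bonds only one of the two hydroquinone hydroxyls, which prepares step 6.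

Step 6
Reactants: 11 1-(2,5-dihydroxy-3,4,6-trimethoxyphenyl)-3-[4-methoxy-3-(propan-2-yloxy)phenyl]propan-1-one
Product: 12 1-(2-hydroxy-3,4,5,6-tetramethoxyphenyl)-3-[4-methoxy-3-(propan-2-yloxy)phenyl]propan-1-one
Conditions: MeI (1.1 equiv), K2CO3, acetone, Ar, rt
Reagents that add atoms: iodomethane, CI
Why: Williamson methylation under chelation control: the hydroxyl ortho to the ketone is locked in a six-membered hydrogen bond and its phenoxide is poorly nucleophilic, so one equivalent of MeI should alkylate only the other hydroxyl, as in the classical partial methylation of 2,5-dihydroxyaryl ketones; air is excluded to prevent oxidation to the acylquinone.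

Step 7
Reactants: 12 1-(2-hydroxy-3,4,5,6-tetramethoxyphenyl)-3-[4-methoxy-3-(propan-2-yloxy)phenyl]propan-1-one
Product: 15 5,6,7,8-tetramethoxy-2-[4-methoxy-3-(propan-2-yloxy)phenyl]-4H-chromen-4-one, via chalcone 13 (not isolated), via flavanone 14 (not isolated)
Conditions: Pd(OCOCF3)2 (10 mol %), 5-nitro-1,10-phenanthroline (20 mol %), DMSO, O2 (1 atm), 100 °C
Reagents that add atoms: none
Why: Aerobic dehydrogenative cyclization of a 2'-hydroxydihydrochalcone: a divalent palladium enolate undergoes β-hydride elimination to chalcone 13, the phenol closes ring C by 6-endo-trig oxa-Michael addition to flavanone 14, and a second enolate/β-hydride elimination gives the flavone while O2 reoxidizes zerovalent palladium.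

Step 8
Reactants: 15 5,6,7,8-tetramethoxy-2-[4-methoxy-3-(propan-2-yloxy)phenyl]-4H-chromen-4-one
Product: 17 Gardenin D, 5-hydroxy-2-(3-hydroxy-4-methoxyphenyl)-6,7,8-trimethoxy-4H-chromen-4-one, via bis(dichloroboryl) ether 16 (not isolated)
Conditions: BCl3 (4 equiv), CH2Cl2, −78 → 0 °C; then MeOH/H2O
Reagents that add atoms: none
Why: Lewis-acid ether cleavage: boron bound to the C4 carbonyl delivers chloride to the peri C5 methyl ether through a six-membered chelate, and the secondary isopropyl ether ionizes far faster than any methyl ether, so the methoxy groups at C6, C7, C8 and C4' should survive at low temperature; the borates 16 are hydrolysed on work-up.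

## Compound list

1 | 1,2,3,4-tetramethoxybenzene | COc1ccc(OC)c(OC)c1OC | starting material
2 | (2,3,4,5-tetramethoxyphenyl)lithium | [Li]c1cc(OC)c(OC)c(OC)c1OC | intermediate (not isolated)
3 | lithium trimethoxy(2,3,4,5-tetramethoxyphenyl)borate | [Li+].CO[B-](OC)(OC)c1cc(OC)c(OC)c(OC)c1OC | intermediate (not isolated)
4 | 2,3,4,5-tetramethoxyphenol | COc1cc(O)c(OC)c(OC)c1OC | intermediate
5 | 2,3,5-trimethoxycyclohexa-2,5-diene-1,4-dione | COC1=CC(=O)C(OC)=C(OC)C1=O | intermediate
6 | 3-(3-hydroxy-4-methoxyphenyl)propanoic acid | COc1ccc(CCC(=O)O)cc1O | starting material
7 | propan-2-yl 3-[4-methoxy-3-(propan-2-yloxy)phenyl]propanoate | COc1ccc(CCC(=O)OC(C)C)cc1OC(C)C | intermediate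
8 | bis(2-methylpropyl){3-[4-methoxy-3-(propan-2-yloxy)phenyl]-1-(propan-2-yloxy)propoxy}alumane (racemic) | COc1ccc(CCC(OC(C)C)O[Al](CC(C)C)CC(C)C)cc1OC(C)C | intermediate (not isolated)
9 | 3-[4-methoxy-3-(propan-2-yloxy)phenyl]propanal | COc1ccc(CCC=O)cc1OC(C)C | intermediate
10 | 4-hydroxy-2,3,5-trimethoxy-6-{3-[4-methoxy-3-(propan-2-yloxy)phenyl]propanoyl}cyclohexa-2,4-dien-1-one (racemic) | COc1ccc(CCC(=O)C2C(=O)C(OC)=C(OC)C(O)=C2OC)cc1OC(C)C | intermediate (not isolated)
11 | 1-(2,5-dihydroxy-3,4,6-trimethoxyphenyl)-3-[4-methoxy-3-(propan-2-yloxy)phenyl]propan-1-one | COc1ccc(CCC(=O)c2c(O)c(OC)c(OC)c(O)c2OC)cc1OC(C)C | intermediate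
12 | 1-(2-hydroxy-3,4,5,6-tetramethoxyphenyl)-3-[4-methoxy-3-(propan-2-yloxy)phenyl]propan-1-one | COc1ccc(CCC(=O)c2c(O)c(OC)c(OC)c(OC)c2OC)cc1OC(C)C | intermediate
13 | (2E)-1-(2-hydroxy-3,4,5,6-tetramethoxyphenyl)-3-[4-methoxy-3-(propan-2-yloxy)phenyl]prop-2-en-1-one | COc1ccc(/C=C/C(=O)c2c(O)c(OC)c(OC)c(OC)c2OC)cc1OC(C)C | intermediate (not isolated)
14 | 5,6,7,8-tetramethoxy-2-[4-methoxy-3-(propan-2-yloxy)phenyl]-2,3-dihydro-4H-chromen-4-one (racemic) | COc1ccc(C2CC(=O)c3c(OC)c(OC)c(OC)c(OC)c3O2)cc1OC(C)C | intermediate (not isolated)
15 | 5,6,7,8-tetramethoxy-2-[4-methoxy-3-(propan-2-yloxy)phenyl]-4H-chromen-4-one | COc1ccc(-c2cc(=O)c3c(OC)c(OC)c(OC)c(OC)c3o2)cc1OC(C)C | intermediate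
16 | 5-[(dichloroboranyl)oxy]-2-{3-[(dichloroboranyl)oxy]-4-methoxyphenyl}-6,7,8-trimethoxy-4H-chromen-4-one | COc1ccc(-c2cc(=O)c3c(OB(Cl)Cl)c(OC)c(OC)c(OC)c3o2)cc1OB(Cl)Cl | intermediate (not isolated)
17 | Gardenin D, 5-hydroxy-2-(3-hydroxy-4-methoxyphenyl)-6,7,8-trimethoxy-4H-chromen-4-one | COc1ccc(-c2cc(=O)c3c(O)c(OC)c(OC)c(OC)c3o2)cc1O | target

## Step count and risk

Total step count: 8.
Longest linear sequence: 6 steps (1 → 4 → 5 → 11 → 12 → 15 → 17; the branch from 6 through 7 and 9 is equally long).

Steps least certain to work:

**Step 5 (key step).** The most likely failure is acylation on oxygen instead of carbon. The lone C–H carbon of 5 is flanked by a carbonyl and a methoxy-bearing carbon and is the electron-rich α-carbon of a vinylogous ester, so radical combination there is slower than at an unhindered quinone carbon. A second failure mode is quenching of the quinone triplet by electron transfer from the dialkoxyarene of 9, or hydrogen abstraction at the benzylic or isopropyl-methine position, giving low conversion or reduction of 5 without C–C bond formation.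
Fallback (sets out from 4 and 9, returns at 12, and so also replaces step 6): phenol 4 is protected with MeOCH2Cl and i-Pr2NEt as 1,2,3,4-tetramethoxy-5-(methoxymethoxy)benzene F1. F1 is lithiated with n-BuLi in THF at its only ring C–H, which lies between the acetal and a methoxy group, and the aryllithium is added at −78 °C to aldehyde 9 to give the benzylic alcohol 3-[4-methoxy-3-(propan-2-yloxy)phenyl]-1-[2,3,4,5-tetramethoxy-6-(methoxymethoxy)phenyl]propan-1-ol F2. Dess–Martin oxidation gives the corresponding propan-1-one F3, and HCl in MeOH removes the acetal to give 12. The radical union is thereby replaced by a polar one in which the ring carbon is made nucleophilic.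

**Step 7.** The most likely failure is stalling at the chalcone or flavanone stage or loss of catalyst activity: the ketone is flanked by two ortho substituents, so the palladium enolate must form at a hindered, twisted carbonyl. Oxidative degradation of the electron-rich ring A at 100 °C under O2 is the other concern.
Fallback (from 12, back at 15): Me3SiOTf and Et3N convert 12 into the bis-silyl derivative F4, a (Z)-trimethylsilyl enol ether that also carries an aryl trimethylsilyl ether. Saegusa–Ito oxidation with Pd(OAc)2 in MeCN and desilylation on work-up give chalcone 13, now isolated. Catalytic I2 in DMSO at 130 °C then closes and dehydrogenates 13 through 14 to 15.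

**Step 8.** The most likely failure is loss of chemoselectivity in ether cleavage. Once the C5 oxygen is bound to boron, the neighbouring C6 methoxy group can be cleaved as well, and the C4' methoxy group next to the C3' borate is similarly exposed, so over-demethylation may occur.
Fallback (from 15, back at 17): the two ethers are removed in separate operations by different mechanisms. Heating 15 with HCl in EtOH protonates the pyranone carbonyl and cleaves only the peri methyl ether, giving 5-hydroxy-6,7,8-trimethoxy-2-[4-methoxy-3-(propan-2-yloxy)phenyl]-4H-chromen-4-one F5. The isopropyl ether of F5 is then cleaved with AlCl3 in CH2Cl2 at 0 °C, where a secondary alkyl aryl ether ionizes and methyl ethers do not. Any early loss of the isopropyl group in the first operation is harmless.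

**Step 1.** The most likely failure is incomplete metalation, or over-oxidation of the very electron-rich phenol by excess peroxide during boronate oxidation.
Fallback (from 1, back at 4): Rieche formylation of 1 (Cl2CHOMe, TiCl4, CH2Cl2, 0 °C) gives 2,3,4,5-tetramethoxybenzaldehyde F6. Baeyer–Villiger (Dakin-type) oxidation with mCPBA gives 2,3,4,5-tetramethoxyphenyl formate F7, which K2CO3 in MeOH cleaves to 4.

## Further compounds

F1 | step 5 | 1,2,3,4-tetramethoxy-5-(methoxymethoxy)benzene | COCOc1cc(OC)c(OC)c(OC)c1OC
F2 | step 5 | 3-[4-methoxy-3-(propan-2-yloxy)phenyl]-1-[2,3,4,5-tetramethoxy-6-(methoxymethoxy)phenyl]propan-1-ol (racemic) | COCOc1c(OC)c(OC)c(OC)c(OC)c1C(O)CCc1ccc(OC)c(OC(C)C)c1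
F3 | step 5 | 3-[4-methoxy-3-(propan-2-yloxy)phenyl]-1-[2,3,4,5-tetramethoxy-6-(methoxymethoxy)phenyl]propan-1-one | COCOc1c(OC)c(OC)c(OC)c(OC)c1C(=O)CCc1ccc(OC)c(OC(C)C)c1
F4 | step 7 | {[(1Z)-3-[4-methoxy-3-(propan-2-yloxy)phenyl]-1-{2,3,4,5-tetramethoxy-6-[(trimethylsilyl)oxy]phenyl}prop-1-en-1-yl]oxy}trimethylsilane | COc1ccc(C/C=C(\O[Si](C)(C)C)c2c(O[Si](C)(C)C)c(OC)c(OC)c(OC)c2OC)cc1OC(C)C
F5 | step 8 | 5-hydroxy-6,7,8-trimethoxy-2-[4-methoxy-3-(propan-2-yloxy)phenyl]-4H-chromen-4-one | COc1ccc(-c2cc(=O)c3c(O)c(OC)c(OC)c(OC)c3o2)cc1OC(C)C
F6 | step 1 | 2,3,4,5-tetramethoxybenzaldehyde | COc1cc(C=O)c(OC)c(OC)c1OC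
F7 | step 1 | 2,3,4,5-tetramethoxyphenyl formate | COc1cc(OC=O)c(OC)c(OC)c1OC
A1 | alternative 1 | 1-[3-(benzyloxy)-4-methoxyphenyl]-3-(2,6-dibromo-3,4,5-trimethoxyphenyl)propane-1,3-dione | COc1ccc(C(=O)CC(=O)c2c(Br)c(OC)c(OC)c(OC)c2Br)cc1OCc1ccccc1
A2 | alternative 1 | 2-[3-(benzyloxy)-4-methoxyphenyl]-5-bromo-6,7,8-trimethoxy-4H-chromen-4-one | COc1ccc(-c2cc(=O)c3c(Br)c(OC)c(OC)c(OC)c3o2)cc1OCc1ccccc1
A3 | alternative 2 | 2-methoxy-5-(6,7,8-trimethoxy-4-oxo-4H-chromen-2-yl)phenyl acetate | COc1ccc(-c2cc(=O)c3cc(OC)c(OC)c(OC)c3o2)cc1OC(C)=O
A4 | alternative 2 | 5-(5-hydroxy-6,7,8-trimethoxy-4-oxo-4H-chromen-2-yl)-2-methoxyphenyl acetate (Gardenin D 3'-acetate) | COc1ccc(-c2cc(=O)c3c(O)c(OC)c(OC)c(OC)c3o2)cc1OC(C)=O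
A5 | alternative 3 | 2-[3-(benzyloxy)-4-methoxyphenyl]-5-hydroxy-6,7-dimethoxy-4H-chromen-4-one | COc1ccc(-c2cc(=O)c3c(O)c(OC)c(OC)cc3o2)cc1OCc1ccccc1
A6 | alternative 3 | 2-[3-(benzyloxy)-4-methoxyphenyl]-5,8-dihydroxy-6,7-dimethoxy-4H-chromen-4-one | COc1ccc(-c2cc(=O)c3c(O)c(OC)c(OC)c(O)c3o2)cc1OCc1ccccc1
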